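**Retrosynthetic overview**
- Kanzonol C is cut at the C(α)–C(=O) bond of the enone. In the forward sense this is an intermolecular alkyne hydroacylation: the formyl C–H of 2,4-dihydroxy-3-prenylbenzaldehyde adds across the triple bond of 4-ethynyl-2-prenylphenol, with all three phenols free, as the last step.
- Enabling feature: the free hydroxyl at C-2' of the ketone-bearing (resorcinol) ring, ortho to the carbonyl carbon. In the aldehyde precursor the atoms O-2', C-2', C-1' and the formyl carbon close a five-membered chelate with rhodium, which directs C–H activation and blocks decarbonylation.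
- Each prenyl group sits ortho to a phenol oxygen, so each is installed by Pd-catalysed O-(1,1-dimethylallylation) followed by aromatic Claisen rearrangement, starting from 2,4-dihydroxybenzaldehyde and 4-hydroxybenzaldehyde.
- The alkyne comes from Ohira–Bestmann homologation of 4-hydroxy-3-prenylbenzaldehyde.
- No ring is formed: both benzene rings are bought intact, and the only stereochemical element (the E double bond) arises in the key step.

Key step: step 7

Remark on the chemistry: Kanzonol C has no stereocentre, so "single enantiomer" reduces to control of the E geometry of the C(α)=C(β) bond.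

**Route**

Step 1
Reactants: 1 2-methylbut-3-en-2-ol
Product: 2 methyl (2-methylbut-3-en-2-yl) carbonate
Conditions: n-BuLi, THF, −78 °C; then ClCO2Me, −78 °C → rt
Reagents that add atoms: methyl chloroformate, COC(=O)Cl
Why: Alkoxycarbonylation of the lithium tertiary alkoxide with a chloroformate is fast and irreversible and should give the tertiary allylic carbonate cleanly.

Step 2
Reactants: 3 2,4-dihydroxybenzaldehyde; 2 methyl (2-methylbut-3-en-2-yl) carbonate
Product: 4 2-hydroxy-4-[(2-methylbut-3-en-2-yl)oxy]benzaldehyde
Conditions: Pd(PPh3)4 (2 mol%), THF, 0 °C → rt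
Reagents that add atoms: none
Why: In this decarboxylative Tsuji–Trost O-allylation the phenoxide should attack the 1,1-dimethylallyl–palladium cation at its more substituted terminus under kinetic control at low temperature, and the 4-OH should react because the 2-OH is held in the hydrogen bond to the formyl group and is less acidic.

Step 3
Reactants: 4 2-hydroxy-4-[(2-methylbut-3-en-2-yl)oxy]benzaldehyde
Product: 6 2,4-dihydroxy-3-(3-methylbut-2-en-1-yl)benzaldehyde, via ortho-dienone 5 (not isolated)
Conditions: PhNEt2, 180 °C, Ar
Reagents that add atoms: none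
Why: Aromatic Claisen rearrangement ([3,3]) and tautomerisation should deliver the allyl unit with inverted termini, as a prenyl group, to C-3, the ortho position favoured because the O-2–H···O=C chelate fixes C-3/C-4 double-bond character, while the basic solvent suppresses acid-induced loss of isoprene.

Step 4
Reactants: 7 4-hydroxybenzaldehyde; 2 methyl (2-methylbut-3-en-2-yl) carbonate
Product: 8 4-[(2-methylbut-3-en-2-yl)oxy]benzaldehyde
Conditions: Pd(PPh3)4 (2 mol%), THF, 0 °C → rt
Reagents that add atoms: none
Why: The same decarboxylative Tsuji–Trost O-allylation should give the tertiary (reverse-prenyl) aryl ether as the kinetic product, the released methoxide serving as the base.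

Step 5
Reactants: 8 4-[(2-methylbut-3-en-2-yl)oxy]benzaldehyde
Product: 10 4-hydroxy-3-(3-methylbut-2-en-1-yl)benzaldehyde, via ortho-dienone 9 (not isolated)
Conditions: PhNEt2, 180 °C, Ar
Reagents that add atoms: none
Why: Aromatic Claisen rearrangement to either of the two equivalent ortho positions (the para position is blocked by the formyl group) followed by tautomerisation should give the ortho-prenylphenol.

Step 6
Reactants: 10 4-hydroxy-3-(3-methylbut-2-en-1-yl)benzaldehyde
Product: 12 4-ethynyl-2-(3-methylbut-2-en-1-yl)phenol, via diazoalkene 11 (not isolated)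
Conditions: Ohira–Bestmann reagent (1.5 equiv), K2CO3 (3 equiv), MeOH, rt
Reagents that add atoms: dimethyl (1-diazo-2-oxopropyl)phosphonate, CC(=O)C(=[N+]=[N-])P(=O)(OC)OC
Why: In this Seyferth–Gilbert homologation (Ohira–Bestmann variant) methanolysis frees the diazomethylphosphonate anion, Horner–Wadsworth–Emmons olefination gives the diazoalkene, and loss of N2 with a 1,2-hydrogen shift should give the terminal alkyne under carbonate conditions that leave the prenyl group untouched.

Step 7
Reactants: 6 2,4-dihydroxy-3-(3-methylbut-2-en-1-yl)benzaldehyde; 12 4-ethynyl-2-(3-methylbut-2-en-1-yl)phenol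
Product: 13 Kanzonol C, (E)-1-[2,4-dihydroxy-3-(3-methylbut-2-en-1-yl)phenyl]-3-[4-hydroxy-3-(3-methylbut-2-en-1-yl)phenyl]prop-2-en-1-one
Conditions: [RhCl(cod)]2 (2.5 mol%), dppf (5 mol%), Na2CO3 (10 mol%), toluene, 90 °C, Ar, slow addition of 12
Reagents that add atoms: none
Why: Carbonate converts the O-2 hydroxyl of 6 into a rhodium(I) phenoxide, oxidative addition of the adjacent formyl C–H gives a five-membered acyl(hydrido)rhodium(III) chelate (Rh–O-2–C-2–C-1–C=O) that resists decarbonylation, syn hydrorhodation of the alkyne of 12 places H on the aryl-bearing carbon and Rh on the terminal carbon, and C(acyl)–C(alkenyl) reductive elimination forms the C(α)–C(=O) bond and returns Rh(I). The closest known reaction type is the rhodium/diphosphine-catalysed, chelation-assisted intermolecular hydroacylation of alkynes with salicylaldehydes, which gives 2-hydroxyaryl alkenyl ketones. No ring is closed and no stereocentre is formed; the E geometry follows from the syn addition of acyl and H across the triple bond. The step needs regioselectivity (acyl to the terminal alkyne carbon), which the monosubstituted alkyne should secure because the bulky chelated acyl–rhodium fragment goes to the unhindered CH terminus, with the bite angle of the diphosphine as a second lever. It needs chemoselectivity for the alkyne over the two prenyl olefins, which their trisubstitution secures, and for the formyl C–H over the three O–H bonds, which the chelate secures. Substoichiometric base, an aprotic solvent and the absence of a 6'-hydroxyl should keep the 2'-hydroxychalcone from closing to the flavanone, and slow addition of 12 limits alkyne oligomerisation.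

**Compound list**

1 | 2-methylbut-3-en-2-ol | C=CC(C)(C)O | starting material
2 | methyl (2-methylbut-3-en-2-yl) carbonate | COC(=O)OC(C)(C)C=C | intermediate
3 | 2,4-dihydroxybenzaldehyde | O=Cc1ccc(O)cc1O | starting material
4 | 2-hydroxy-4-[(2-methylbut-3-en-2-yl)oxy]benzaldehyde | C=CC(C)(C)Oc1ccc(C=O)c(O)c1 | intermediate
5 | ortho-dienone, 2-hydroxy-3-(3-methylbut-2-en-1-yl)-4-oxocyclohexa-1,5-diene-1-carbaldehyde (not isolated) | O=CC1=C(O)C(CC=C(C)C)C(=O)C=C1 | intermediate
6 | 2,4-dihydroxy-3-(3-methylbut-2-en-1-yl)benzaldehyde | CC(C)=CCc1c(O)ccc(C=O)c1O | intermediate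
7 | 4-hydroxybenzaldehyde | O=Cc1ccc(O)cc1 | starting material
8 | 4-[(2-methylbut-3-en-2-yl)oxy]benzaldehyde | C=CC(C)(C)Oc1ccc(C=O)cc1 | intermediate
9 | ortho-dienone, 3-(3-methylbut-2-en-1-yl)-4-oxocyclohexa-1,5-diene-1-carbaldehyde (not isolated) | O=CC1=CC(CC=C(C)C)C(=O)C=C1 | intermediate
10 | 4-hydroxy-3-(3-methylbut-2-en-1-yl)benzaldehyde | CC(C)=CCc1cc(C=O)ccc1O | intermediate
11 | diazoalkene, 4-(2-diazoethenyl)-2-(3-methylbut-2-en-1-yl)phenol (not isolated) | CC(C)=CCc1cc(C=C=[N+]=[N-])ccc1O | intermediate
12 | 4-ethynyl-2-(3-methylbut-2-en-1-yl)phenol | CC(C)=CCc1cc(C#C)ccc1O | intermediate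
13 | Kanzonol C | CC(C)=CCc1cc(/C=C/C(=O)c2ccc(O)c(CC=C(C)C)c2O)ccc1O | target

**Step count and risks**

Total steps: 7. Longest linear sequence: 5 (steps 1, 4, 5, 6, 7).

Steps most likely to fail:

1. Step 7. The hydrorhodation may leak regiochemically, delivering the acyl group to the internal alkyne carbon. The terminal arylalkyne may also oligomerise at rhodium, the free phenols may slow catalyst turnover, and base may induce oxa-Michael closure of the product. The fallback sets out from 6 and 12 and returns to the route at 13. Both partners would be protected with MOMCl/NaH in DMF to give 2,4-bis(methoxymethoxy)-3-(3-methylbut-2-en-1-yl)benzaldehyde F1 and 4-ethynyl-1-(methoxymethoxy)-2-(3-methylbut-2-en-1-yl)benzene F2. Syn hydrozirconation of F2 with Cp2Zr(H)Cl in CH2Cl2 should give the (E)-alkenylzirconocene chloride F3, which is not isolated. Its ZnBr2-catalysed addition to F1 forms the same C–C bond with the regiochemistry and E geometry fixed by the hydrometalation, giving the racemic allylic alcohol (E)-1-[2,4-bis(methoxymethoxy)-3-(3-methylbut-2-en-1-yl)phenyl]-3-[4-(methoxymethoxy)-3-(3-methylbut-2-en-1-yl)phenyl]prop-2-en-1-ol F4. MnO2 in CH2Cl2 should oxidise this doubly activated alcohol, destroying the carbinol stereocentre, to the tris-MOM chalcone (E)-1-[2,4-bis(methoxymethoxy)-3-(3-methylbut-2-en-1-yl)phenyl]-3-[4-(methoxymethoxy)-3-(3-methylbut-2-en-1-yl)phenyl]prop-2-en-1-one F5. Brief treatment with dilute HCl in MeOH at rt should then remove the three MOM groups and give 13.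

2. Step 3. The [3,3] shift may go in part to C-5 instead of C-3, the tertiary ether may fragment with loss of isoprene, and the ortho-prenylphenol may cyclise onto its own olefin on prolonged heating. The fallback sets out from 3 and returns at 6. It is a direct C-prenylation of the dianion of 3 with prenyl bromide in aqueous KOH at 0 °C → rt, in which C-3, flanked by both phenoxide oxygens, is the most nucleophilic carbon. No new compound is made on the way.

3. Step 6. The olefination may be slow because under carbonate the formyl group is deactivated as a para-phenoxide (a vinylogous carboxylate), so that methanolysis and decay of the diazophosphonate outrun it. The fallback sets out from 8 and returns at 12, with the order of events changed so that the homologation runs on a neutral aryl ether. Ohira–Bestmann homologation of 8 should proceed through the diazoalkene 1-(2-diazoethenyl)-4-[(2-methylbut-3-en-2-yl)oxy]benzene F6, not isolated, to 1-ethynyl-4-[(2-methylbut-3-en-2-yl)oxy]benzene F7. Aromatic Claisen rearrangement of F7 in dilute PhNEt2 at 170–180 °C, through the ortho-dienone 4-ethynyl-6-(3-methylbut-2-en-1-yl)cyclohexa-2,4-dien-1-one F8, not isolated, should then give 12.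

**Further compounds**

F1 | step 7 | 2,4-bis(methoxymethoxy)-3-(3-methylbut-2-en-1-yl)benzaldehyde | CC(C)=CCc1c(OCOC)ccc(C=O)c1OCOC
F2 | step 7 | 4-ethynyl-1-(methoxymethoxy)-2-(3-methylbut-2-en-1-yl)benzene | CC(C)=CCc1cc(C#C)ccc1OCOC
F3 | step 7 | (E)-alkenylzirconocene chloride from F2 (not isolated) | CC(C)=CCc1cc(/C=C/[Zr](Cl)(C2C=CC=C2)C2C=CC=C2)ccc1OCOC
F4 | step 7 | (E)-1-[2,4-bis(methoxymethoxy)-3-(3-methylbut-2-en-1-yl)phenyl]-3-[4-(methoxymethoxy)-3-(3-methylbut-2-en-1-yl)phenyl]prop-2-en-1-ol (racemic) | CC(C)=CCc1cc(/C=C/C(O)c2ccc(OCOC)c(CC=C(C)C)c2OCOC)ccc1OCOC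
F5 | step 7 | (E)-1-[2,4-bis(methoxymethoxy)-3-(3-methylbut-2-en-1-yl)phenyl]-3-[4-(methoxymethoxy)-3-(3-methylbut-2-en-1-yl)phenyl]prop-2-en-1-one | CC(C)=CCc1cc(/C=C/C(=O)c2ccc(OCOC)c(CC=C(C)C)c2OCOC)ccc1OCOC
F0 | step 3 | none | none
F6 | step 6 | 1-(2-diazoethenyl)-4-[(2-methylbut-3-en-2-yl)oxy]benzene (not isolated) | C=CC(C)(C)Oc1ccc(C=C=[N+]=[N-])cc1
F7 | step 6 | 1-ethynyl-4-[(2-methylbut-3-en-2-yl)oxy]benzene | C=CC(C)(C)Oc1ccc(C#C)cc1
F8 | step 6 | 4-ethynyl-6-(3-methylbut-2-en-1-yl)cyclohexa-2,4-dien-1-one (not isolated) | C#CC1=CC(CC=C(C)C)C(=O)C=C1
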